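The elm run is the reference: the orders asked are taken at its charge.

| flask | Z | E | time |
|---|---|---|---|
| elm | 120 mM | 240 mM |  |
| maple | 60.0 mM | 180 mM |  |
| oak | 240 mM | 240 mM |  |
| alder | 120 mM | 720 mM |  |
| ash | 240 mM | 720 mM | 33 h |

| elm run: time / h | elm run: [Z] / mM | maple run: time / h | maple run: [Z] / mM | oak run: time / h | oak run: [Z] / mM | alder run: time / h | alder run: [Z] / mM |
|---|---|---|---|---|---|---|---|
| 1.2 | 84.2 | 1.2 | 43.4 | 1.2 | 172.0 | 1.2 | 71.5 |
| 3.6 | 72.5 | 3.6 | 37.7 | 3.6 | 149.8 | 3.6 | 67.0 |
| 6.9 | 65.3 | 6.9 | 33.8 | 6.9 | 124.8 | 6.9 | 55.2 |
| 11 | 47.7 | 11 | 22.9 | 11 | 95.3 | 11 | 43.7 |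
| 16 | 32.1 | 16 | 15.8 | 16 | 70.2 | 16 | 30.7 |
| 21 | 28.3 | 21 | 11.9 | 21 | 54.5 | 21 | 22.3 |
| 27 | 16.8 | 27 | 9.2 | 27 | 33.1 | 27 | 17.5 |
| 33 | 13.0 | 33 | 4.8 | 33 | 25.5 | 33 | 13.5 |

(readings scatter by 2 mM)

- Overall: Z + E -> G.
- Constant volume, constant temperature.
- "The second partner" is E.
- An order is taken over about fifteen percent of the charge, up and down.

1. the exponent of [E] in the starting rate at the charge of the elm run (at the point where two percent of the Z have become G)
2. the exponent of [Z] in the starting rate at the charge of the elm run (at the point where two percent of the Z have become G) (one fixed amount of G, the same in the runs compared)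
3. Z in the ash run at 33 h, as a share of the Z charged

In the elm run Z falls at 29.8 mM/h on average up to 1.2 h, then at 4.88 mM/h up to 3.6 h. That is slower by a factor of 6.11. The reckoning here reads this first fall as a fast hold of Z by E, a pre-equilibrium, and takes the rate of G as proportional to the held amount.

In the elm run, the first reading of Z, at 1.2 h, over the Z charged gives 0.702, taken here as the free share; it is a reading and carries the scatter. With cZ fixed and held over free proportional to cE, the held amount has an exponent in E equal to the free share, so this reckoning puts the order in E at 0.702, and the rate rises with cE.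

The oak run has twice the Z of the elm run, and its first fall is 1.90 times as large, which, with the rate taken as proportional to the held amount, reads as an order in Z of 0.926. The alder run has 3.00 times the E of the elm run. Taken as proportional to cE, held over free goes from 0.425 to 1.28, and this reckoning puts the starting rate of the alder run at 1.88 times that of the elm run.

The slowing goes on. Over the last stretch the readings of Z in the elm run fall at 0.633 mM/h, a further factor of 7.71, and those of the alder run at 0.667 mM/h. The ash run has the E of the alder run and twice its Z. Scaling the final share of the alder run by the oak-to-elm ratio of final shares gives 11.0% left in the ash run.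

The forecast gives −0.2 for E, 1 for Z and 11% for the ash run, saying “More E therefore mildly retards the reaction”, so it differs from this reckoning in the sign of the order in E.

The flask gives 0.74 in E, 1.0 in Z and 9.24% of the Z charged left in the ash run at 33 h.

    Z + E ⇌ X, settled at all times (2.180 /M)
    X → G (0.1966 /h)
    Z → Qe (0.05868 /h)
    2 E → Xo (1.091 /M/h)

The order in E stands beside the free share of 0.702 read from the elm run. At the early point named in the question, the elm run makes G at 6.4 mM/h. Carried to the alder run, the free share gave 1.88, and the alder run makes G at 1.9 times the rate of the elm run at that point.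

(The runs were generated by integration with made-up constants; the scatter is artificial.)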